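**Plan**

1. Locants are those of 2-benzopyran for the core (C1, O2, C3, C4, C4a, C5–C8, C8a) and C9–C14 for the side chain (C9/C10 epoxide, C11=C12, C13, C14).
2. Retrosynthesis: cut O2–C3 (cycloisomerisation of a C3≡C4 alkyne onto the C1 enol), then C4a–C8a and C7–C8 together (Diels–Alder), then C4–C4a (Sonogashira); the side chain comes from two Wittig olefinations and an epoxy-aldehyde-to-alkyne homologation.
3. Enabling feature: in the carbocycle C4a–C5–C6–C7–C8–C8a the tertiary oxygen on C7 sits 1,4 to C4a, with the C6 ketone and the C4a=C5 bond between them. This is the β-eliminated form of a 7-oxabicyclo[2.2.1]heptene silyl enol ether, i.e. a dearomatised 2-methyl-3-silyloxyfuran (furan C2 = C7, furan O = O7, C3 = C6, C5 = C4a). O8–C8–C8a–C1 is a cis β-oxyacrylate, supplied ring-locked as a 1,3-dioxin-4-one.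
4. Forward: epoxy-alkyne 11 is joined to iodofuran 16; the Diels–Alder step closes the carbocycle with a temporary oxygen bridge and a temporary dioxanone ring; reduction and fluoride unzip both; silver closes the pyran ring last.
5. Stereochemistry: C13/C14 from ethyl (S)-3-hydroxybutanoate plus Fráter–Seebach methylation; C9/C10 from Sharpless epoxidation; C7/C8 from the Diels–Alder step (endo mode gives O8 trans to O7; the menthone ketal gives the absolute sense).

Key step: step 17

Assumption: cycloaddition to the menthone-derived spiro-dioxinone is taken to occur on the face flanked by the ring CH2 of the menthane unit, anti to the isopropyl-bearing carbon. Spiro-epimer 22 is drawn so that this face leads to (7S,8R); if the sense is opposite, the other spiro-epimer from step 16 is used.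

**Side chain**

Step 1
Reactants: 1 ethyl (3S)-3-hydroxybutanoate
Product: 2 ethyl (2S,3S)-3-hydroxy-2-methylbutanoate
Conditions: LiN(iPr)2 (2.2 equiv), THF, −78 to −20 °C; then MeI, DMPU, −78 to 0 °C
Reagents that add atoms: iodomethane CI
Why: Fráter–Seebach alkylation, in which the chelated lithium alkoxide–enolate dianion should be methylated anti to the C3 methyl group and so set the anti C13/C14 pair.

Step 2
Reactants: 2 ethyl (2S,3S)-3-hydroxy-2-methylbutanoate
Product: 3 ethyl (2S,3S)-3-[(tert-butyldimethylsilyl)oxy]-2-methylbutanoate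
Conditions: tert-butyldimethylsilyl chloride, imidazole, DMF, 25 °C
Reagents that add atoms: tert-butyldimethylsilyl chloride CC(C)(C)[Si](C)(C)Cl
Why: Standard silylation of a secondary alcohol, needed so that the β-oxygen survives the reductions and olefinations.

Step 3
Reactants: 3 ethyl (2S,3S)-3-[(tert-butyldimethylsilyl)oxy]-2-methylbutanoate
Product: 4 (2S,3S)-3-[(tert-butyldimethylsilyl)oxy]-2-methylbutanal
Conditions: iBu2AlH (1.1 equiv), CH2Cl2, −78 °C; aqueous KNaC4H4O6
Reagents that add atoms: none
Why: Partial ester reduction, in which the aluminium hemiacetal should persist at −78 °C and release the aldehyde only on work-up, without epimerising the α-centre.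

Step 4
Reactants: 4 (2S,3S)-3-[(tert-butyldimethylsilyl)oxy]-2-methylbutanal
Product: 5 (2E,4R,5S)-5-[(tert-butyldimethylsilyl)oxy]-2,4-dimethylhex-2-enal
Conditions: 2-(triphenylphosphoranylidene)propanal, toluene, 80 °C
Reagents that add atoms: 2-(triphenylphosphoranylidene)propanal CC(C=O)=P(c1ccccc1)(c1ccccc1)c1ccccc1
Why: Wittig olefination with a stabilised ylide, which should give the E trisubstituted enal (C11=C12) directly at the aldehyde oxidation level.

Step 5
Reactants: 5 (2E,4R,5S)-5-[(tert-butyldimethylsilyl)oxy]-2,4-dimethylhex-2-enal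
Product: 6 ethyl (2E,4E,6R,7S)-7-[(tert-butyldimethylsilyl)oxy]-2,4,6-trimethylocta-2,4-dienoate
Conditions: ethyl 2-(triphenylphosphoranylidene)propanoate, toluene, 60 °C
Reagents that add atoms: ethyl 2-(triphenylphosphoranylidene)propanoate CCOC(=O)C(C)=P(c1ccccc1)(c1ccccc1)c1ccccc1
Why: A second E-selective Wittig olefination with a stabilised ylide installs the C9=C10 alkene that will carry the epoxide.

Step 6
Reactants: 6 ethyl (2E,4E,6R,7S)-7-[(tert-butyldimethylsilyl)oxy]-2,4,6-trimethylocta-2,4-dienoate
Product: 7 (2E,4E,6R,7S)-7-[(tert-butyldimethylsilyl)oxy]-2,4,6-trimethylocta-2,4-dien-1-ol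
Conditions: iBu2AlH (2.2 equiv), CH2Cl2, −78 °C; aqueous KNaC4H4O6
Reagents that add atoms: none
Why: 1,2-Reduction of the conjugated ester gives the allylic alcohol required for the directed epoxidation.

Step 7
Reactants: 7 (2E,4E,6R,7S)-7-[(tert-butyldimethylsilyl)oxy]-2,4,6-trimethylocta-2,4-dien-1-ol
Product: 8 [(2S,3S)-3-{(2E,4R,5S)-5-[(tert-butyldimethylsilyl)oxy]-4-methylhex-2-en-2-yl}-2-methyloxiran-2-yl]methanol
Conditions: Ti(OiPr)4 (10 mol %), L-(+)-diisopropyl tartrate (12 mol %), t-BuOOH, 4 Å molecular sieves, CH2Cl2, −20 °C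
Reagents that add atoms: tert-butyl hydroperoxide CC(C)(C)OO
Why: Sharpless asymmetric epoxidation, in which the titanium-bound allylic alcohol directs oxygen to the C9=C10 alkene only and the L-(+)-tartrate should deliver the (2S,3S) epoxide of an E 2-methyl allylic alcohol, i.e. the C9/C10 configuration of the target.

Step 8
Reactants: 8 [(2S,3S)-3-{(2E,4R,5S)-5-[(tert-butyldimethylsilyl)oxy]-4-methylhex-2-en-2-yl}-2-methyloxiran-2-yl]methanol
Product: 9 (2R,3S)-3-{(2E,4R,5S)-5-[(tert-butyldimethylsilyl)oxy]-4-methylhex-2-en-2-yl}-2-methyloxirane-2-carbaldehyde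
Conditions: TEMPO (10 mol %), PhI(OAc)2 (1.1 equiv), CH2Cl2, 25 °C
Reagents that add atoms: none
Why: Oxoammonium oxidation of the primary alcohol under near-neutral conditions should leave the vinyl epoxide intact, and the quaternary α-carbon cannot epimerise.

Step 9
Reactants: 9 (2R,3S)-3-{(2E,4R,5S)-5-[(tert-butyldimethylsilyl)oxy]-4-methylhex-2-en-2-yl}-2-methyloxirane-2-carbaldehyde
Product: 10 tert-butyl({(2S,3R,4E)-5-[(2S,3S)-3-ethynyl-3-methyloxiran-2-yl]-3-methylhex-4-en-2-yl}oxy)dimethylsilane
Conditions: dimethyl (1-diazo-2-oxopropyl)phosphonate, K2CO3, MeOH, 0 to 25 °C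
Reagents that add atoms: dimethyl (1-diazo-2-oxopropyl)phosphonate CC(=O)C(=[N+]=[N-])P(=O)(OC)OC
Why: Ohira–Bestmann homologation of a non-enolisable epoxy aldehyde under mild carbonate conditions should give the terminal alkyne (C3≡C4) without touching the epoxide.

Step 10
Reactants: 10 tert-butyl({(2S,3R,4E)-5-[(2S,3S)-3-ethynyl-3-methyloxiran-2-yl]-3-methylhex-4-en-2-yl}oxy)dimethylsilane
Product: 11 (2S,3R,4E)-5-[(2S,3S)-3-ethynyl-3-methyloxiran-2-yl]-3-methylhex-4-en-2-ol
Conditions: Bu4NF, THF, 0 to 25 °C
Reagents that add atoms: none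
Why: Fluoride desilylation at this robust stage frees the C14 hydroxyl, so that no protecting group has to be removed from the sensitive final product.

**Furan**

Step 11
Reactants: 12 2-methyloxolan-3-one (racemic)
Product: 13 2-methylfuran-3(2H)-one
Conditions: 2-iodoxybenzoic acid (IBX, 1.5 equiv), DMSO–toluene, 70 °C
Reagents that add atoms: none
Why: IBX dehydrogenation of a ketone to its enone, where only the C4–C5 bond can become an endocyclic double bond and the product is a stabilised vinylogous ester.

Step 12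
Reactants: 13 2-methylfuran-3(2H)-one
Product: 14 [(2-methylfuran-3-yl)oxy]tri(propan-2-yl)silane
Conditions: triisopropylsilyl triflate, Et3N, CH2Cl2, 0 °C
Reagents that add atoms: triisopropylsilyl trifluoromethanesulfonate CC(C)[Si](OS(=O)(=O)C(F)(F)F)(C(C)C)C(C)C
Why: O-Silylation of the vinylogous ester carbonyl followed by loss of the C2 proton aromatises the ring to the electron-rich 3-silyloxyfuran.

Step 13
Reactants: 14 [(2-methylfuran-3-yl)oxy]tri(propan-2-yl)silane
Product: 16 [(5-iodo-2-methylfuran-3-yl)oxy]tri(propan-2-yl)silane, via 5-lithio furan 15 (not isolated)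
Conditions: n-BuLi, THF, −78 to −20 °C; then I2, −78 °C
Reagents that add atoms: iodine II
Why: α-Lithiation of a furan at its only free α-position (C5), with the bulky silyl group disfavouring lateral metalation and silyl migration, followed by iodine quench.

Step 14
Reactants: 16 [(5-iodo-2-methylfuran-3-yl)oxy]tri(propan-2-yl)silane; 11 (2S,3R,4E)-5-[(2S,3S)-3-ethynyl-3-methyloxiran-2-yl]-3-methylhex-4-en-2-ol
Product: 17 (2S,3R,4E)-3-methyl-5-{(2S,3S)-3-methyl-3-[(5-methyl-4-{[tri(propan-2-yl)silyl]oxy}furan-2-yl)ethynyl]oxiran-2-yl}hex-4-en-2-ol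
Conditions: Pd(PPh3)2Cl2 (3 mol %), CuI (5 mol %), Et3N, THF, 25 °C
Reagents that add atoms: none
Why: Sonogashira coupling of a 2-iodofuran with a terminal alkyne forms the future C4–C4a bond and should tolerate the free alcohol and the propargylic epoxide at room temperature.

**Dienophile**

Step 15
Reactants: 18 5-(methoxymethylidene)-2,2-dimethyl-1,3-dioxane-4,6-dione
Product: 19 5-(hydroxymethylidene)-2,2-dimethyl-1,3-dioxane-4,6-dione
Conditions: 2 M aqueous HCl, 25 °C
Reagents that add atoms: water O
Why: Addition–elimination of water at the doubly activated enol ether carbon exchanges methoxy for hydroxy.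

Step 16
Reactants: 19 5-(hydroxymethylidene)-2,2-dimethyl-1,3-dioxane-4,6-dione; 20 (−)-menthone, (2S,5R)-5-methyl-2-(propan-2-yl)cyclohexan-1-one
Product: 22 (2R,2'S,5'R)-5'-methyl-2'-(propan-2-yl)spiro[1,3-dioxine-2,1'-cyclohexan]-4-one (spiro centre as in the SMILES), via formylketene 21 (not isolated)
Conditions: toluene, 110 °C; chromatographic separation of the spiro-epimers
Reagents that add atoms: none
Why: Thermal cycloreversion of the Meldrum's acid derivative (loss of acetone and CO2) should give formylketene, which adds across the menthone carbonyl in a hetero-Diels–Alder reaction to give the ring-locked cis β-oxyacrylate carrying the chiral controller.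

**Union and endgame**

Step 17
Reactants: 17 (2S,3R,4E)-3-methyl-5-{(2S,3S)-3-methyl-3-[(5-methyl-4-{[tri(propan-2-yl)silyl]oxy}furan-2-yl)ethynyl]oxiran-2-yl}hex-4-en-2-ol; 22 the spiro-dioxinone
Product: 23 endo Diels–Alder adduct: a 7-oxabicyclo[2.2.1]hept-2-ene (bridgeheads C7 with methyl and C4a with the alkynyl side chain, C6 as triisopropylsilyl enol ether) cis-fused at C8/C8a, on the face anti to the oxygen bridge, to the spiro-menthane 1,3-dioxan-4-one
Conditions: 22 (2 equiv), CH2Cl2, 12 kbar, 25 °C
Reagents that add atoms: none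
Why: A concerted but asynchronous [4+2] cycloaddition in which the silyloxyfuran, most nucleophilic at its methyl-bearing C2 (α to the silyloxy carbon), attacks the β-carbon of the vinylogous carbonate first, so that furan C2 (future C7) bonds to the oxygen-bearing C8 and furan C5 (future C4a) to C8a. The closest known reaction type is the Diels–Alder reaction of 3-alkoxy- and 3-silyloxyfurans with cis-disubstituted cyclic dienophiles such as maleimides, with high pressure as the classical aid for sluggish furan cycloadditions. One ring of the target, the carbocycle C4a–C5–C6–C7–C8–C8a, is closed by suprafacial [4+2] bond formation, while the furan oxygen is carried along as a temporary C7–O–C4a bridge and the dioxanone as a temporary cis-fused ring holding O8 and C1. C7 and C4a are fixed by addition to one furan face, C8 and C8a are cis because the alkene is ring-locked, and the endo mode (lactone under the diene, favoured by secondary overlap and by pressure) places O8 anti to the oxygen bridge, that is trans to the future 7-hydroxyl. The absolute sense comes from the menthone spiroketal, whose isopropyl-bearing carbon is expected to block one face of the dioxinone. The step needs regio-, endo and facial selectivity, which the donor at furan C3, the cis ring of the dienophile and the spiro auxiliary are meant to secure, and the silyl enol ether it leaves stores the C6 ketone for the later bridge opening.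

Step 18
Reactants: 23 the endo Diels–Alder adduct
Product: 24 the corresponding lactol (4-hydroxy-1,3-dioxane, C1 at the aldehyde oxidation level, anomers not assigned)
Conditions: iBu2AlH (2.5 equiv), CH2Cl2, −78 °C; aqueous KNaC4H4O6
Reagents that add atoms: none
Why: Low-temperature hydride reduction of a 1,3-dioxan-4-one should stop at the cyclic hemiacetal, with the epoxide, alkyne and silyl enol ether untouched and one equivalent consumed by the free alcohol.

Step 19
Reactants: 24 the lactol
Product: 26 (5R,6S)-5,6-dihydroxy-4-(hydroxymethylidene)-3-{[(2S,3S)-3-{(2E,4R,5S)-5-hydroxy-4-methylhex-2-en-2-yl}-2-methyloxiran-2-yl]ethynyl}-6-methylcyclohex-2-en-1-one (enol tautomer of the C1 aldehyde, exocyclic C=C geometry mobile), via enone lactol 25 (not isolated)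
Conditions: Bu4NF (1.2 equiv), THF, −40 °C; aqueous NaH2PO4/Na2HPO4 (pH 7); crude product used at once
Reagents that add atoms: none
Why: Fluoride cleaves the silyl enol ether, the C6 enolate expels the β-oxygen bridge from C4a (E1cB opening of a 7-oxanorbornenone, giving the C4a=C5–C6=O enone and leaving O7 on C7 untouched), and the alkoxide then relays opening of the lactol with loss of menthone to free O8 and the C1 aldehyde, the low temperature and neutral quench being chosen to avoid Knoevenagel-type dehydration.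

Step 20
Reactants: 26 the ring-opened hydroxymethylidene enynone
Product: 27 pestaphilone D
Conditions: AgNO3 (10 mol %), acetone, 0 to 25 °C, dark
Reagents that add atoms: none
Why: Monovalent silver activates the C3≡C4 alkyne for 6-endo-dig attack by the C1 formyl/enol oxygen through a pyrylium-type intermediate that loses a proton to give the 4H-pyran-4-ylidene dienone, the cycloisomerisation known for o-alkynylbenzaldehydes, and O7 and O8 cannot reach the alkyne without forming a bridgehead alkene.

**Compound list**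

1 | ethyl (3S)-3-hydroxybutanoate | CCOC(=O)C[C@H](C)O | starting material
2 | ethyl (2S,3S)-3-hydroxy-2-methylbutanoate | CCOC(=O)[C@@H](C)[C@H](C)O | intermediate
3 | ethyl (2S,3S)-3-[(tert-butyldimethylsilyl)oxy]-2-methylbutanoate | CCOC(=O)[C@@H](C)[C@H](C)O[Si](C)(C)C(C)(C)C | intermediate
4 | (2S,3S)-3-[(tert-butyldimethylsilyl)oxy]-2-methylbutanal | O=C[C@@H](C)[C@H](C)O[Si](C)(C)C(C)(C)C | intermediate
5 | (2E,4R,5S)-5-[(tert-butyldimethylsilyl)oxy]-2,4-dimethylhex-2-enal | O=C/C(C)=C/[C@@H](C)[C@H](C)O[Si](C)(C)C(C)(C)C | intermediate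
6 | ethyl (2E,4E,6R,7S)-7-[(tert-butyldimethylsilyl)oxy]-2,4,6-trimethylocta-2,4-dienoate | CCOC(=O)/C(C)=C/C(C)=C/[C@@H](C)[C@H](C)O[Si](C)(C)C(C)(C)C | intermediate
7 | (2E,4E,6R,7S)-7-[(tert-butyldimethylsilyl)oxy]-2,4,6-trimethylocta-2,4-dien-1-ol | OC/C(C)=C/C(C)=C/[C@@H](C)[C@H](C)O[Si](C)(C)C(C)(C)C | intermediate
8 | [(2S,3S)-3-{(2E,4R,5S)-5-[(tert-butyldimethylsilyl)oxy]-4-methylhex-2-en-2-yl}-2-methyloxiran-2-yl]methanol | OC[C@]1(C)O[C@H]1/C(C)=C/[C@@H](C)[C@H](C)O[Si](C)(C)C(C)(C)C | intermediate
9 | (2R,3S)-3-{(2E,4R,5S)-5-[(tert-butyldimethylsilyl)oxy]-4-methylhex-2-en-2-yl}-2-methyloxirane-2-carbaldehyde | O=C[C@]1(C)O[C@H]1/C(C)=C/[C@@H](C)[C@H](C)O[Si](C)(C)C(C)(C)C | intermediate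
10 | tert-butyl({(2S,3R,4E)-5-[(2S,3S)-3-ethynyl-3-methyloxiran-2-yl]-3-methylhex-4-en-2-yl}oxy)dimethylsilane | C#C[C@]1(C)O[C@H]1/C(C)=C/[C@@H](C)[C@H](C)O[Si](C)(C)C(C)(C)C | intermediate
11 | (2S,3R,4E)-5-[(2S,3S)-3-ethynyl-3-methyloxiran-2-yl]-3-methylhex-4-en-2-ol | C#C[C@]1(C)O[C@H]1/C(C)=C/[C@@H](C)[C@H](C)O | intermediate
12 | 2-methyloxolan-3-one (racemic) | CC1OCCC1=O | starting material
13 | 2-methylfuran-3(2H)-one | CC1OC=CC1=O | intermediate
14 | [(2-methylfuran-3-yl)oxy]tri(propan-2-yl)silane | Cc1occc1O[Si](C(C)C)(C(C)C)C(C)C | intermediate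
15 | (5-methyl-4-{[tri(propan-2-yl)silyl]oxy}furan-2-yl)lithium | Cc1oc([Li])cc1O[Si](C(C)C)(C(C)C)C(C)C | intermediate (not isolated)
16 | [(5-iodo-2-methylfuran-3-yl)oxy]tri(propan-2-yl)silane | Cc1oc(I)cc1O[Si](C(C)C)(C(C)C)C(C)C | intermediate
17 | (2S,3R,4E)-3-methyl-5-{(2S,3S)-3-methyl-3-[(5-methyl-4-{[tri(propan-2-yl)silyl]oxy}furan-2-yl)ethynyl]oxiran-2-yl}hex-4-en-2-ol | Cc1oc(C#C[C@]2(C)O[C@H]2/C(C)=C/[C@@H](C)[C@H](C)O)cc1O[Si](C(C)C)(C(C)C)C(C)C | intermediate
18 | 5-(methoxymethylidene)-2,2-dimethyl-1,3-dioxane-4,6-dione | COC=C1C(=O)OC(C)(C)OC1=O | starting material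
19 | 5-(hydroxymethylidene)-2,2-dimethyl-1,3-dioxane-4,6-dione | OC=C1C(=O)OC(C)(C)OC1=O | intermediate
20 | (−)-menthone, (2S,5R)-5-methyl-2-(propan-2-yl)cyclohexan-1-one | CC(C)[C@@H]1CC[C@@H](C)CC1=O | starting material
21 | formylketene | O=CC=C=O | intermediate (not isolated)
22 | (2R,2'S,5'R)-5'-methyl-2'-(propan-2-yl)spiro[1,3-dioxine-2,1'-cyclohexan]-4-one | O=C1C=CO[C@@]2(O1)C[C@H](C)CC[C@H]2C(C)C | intermediate
23 | endo Diels–Alder adduct (7-oxanorbornene silyl enol ether cis-fused to the spiro-menthane dioxanone, O8 anti to the oxygen bridge) | C[C@@]12O[C@@](C#C[C@]5(C)O[C@H]5/C(C)=C/[C@@H](C)[C@H](C)O)(C=C1O[Si](C(C)C)(C(C)C)C(C)C)[C@H]3C(=O)O[C@@]4(C[C@H](C)CC[C@H]4C(C)C)O[C@@H]23 | intermediate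
24 | lactol of 23 (C1 hemiacetal, anomers not assigned) | C[C@@]12O[C@@](C#C[C@]5(C)O[C@H]5/C(C)=C/[C@@H](C)[C@H](C)O)(C=C1O[Si](C(C)C)(C(C)C)C(C)C)[C@H]3C(O)O[C@@]4(C[C@H](C)CC[C@H]4C(C)C)O[C@@H]23 | intermediate
25 | ring-opened 4-hydroxy enone with the menthone lactol still in place | C[C@@]1(O)C(=O)C=C(C#C[C@]5(C)O[C@H]5/C(C)=C/[C@@H](C)[C@H](C)O)[C@H]2C(O)O[C@@]4(C[C@H](C)CC[C@H]4C(C)C)O[C@@H]12 | intermediate (not isolated)
26 | (5R,6S)-5,6-dihydroxy-4-(hydroxymethylidene)-3-{[(2S,3S)-3-{(2E,4R,5S)-5-hydroxy-4-methylhex-2-en-2-yl}-2-methyloxiran-2-yl]ethynyl}-6-methylcyclohex-2-en-1-one | C[C@@]1(O)C(=O)C=C(C#C[C@]2(C)O[C@H]2/C(C)=C/[C@@H](C)[C@H](C)O)C(=CO)[C@H]1O | intermediate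
27 | pestaphilone D | C/C(=C\[C@@H](C)[C@H](C)O)[C@@H]1O[C@@]1(C)C1=CC2=CC(=O)[C@@](C)(O)[C@H](O)C2=CO1 | target

**Count**

Total steps: 20. Longest linear sequence: 15 steps (steps 1–10, 14, 17, 18, 19, 20).

**Steps most likely to fail**

Step 17. The push–pull dienophile may react too slowly with furan 17 under neutral conditions, and heating would invite cycloreversion and erosion of the endo preference. Fallback: the cycloaddition is moved ahead of the fragment union so that a Lewis acid can be used, which the vinyl epoxide of 17 would not tolerate. Iodofuran 16 and dioxinone 22 with Me2AlCl (CH2Cl2, −78 °C) should combine by Mukaiyama–Michael addition at the methyl-bearing furan carbon and ring closure of the resulting enolate to give the bridgehead iodide analogue of 23, F1. iBu2AlH (−78 °C) should give the lactol F2. Bu4NF (THF, −40 °C) should open the bridge and release menthone to give (5R,6S)-5,6-dihydroxy-4-(hydroxymethylidene)-3-iodo-6-methylcyclohex-2-en-1-one, F3. Sonogashira coupling of F3 with alkyne 11 (Pd(PPh3)2Cl2, CuI, Et3N, THF, 25 °C) comes back to the route at 26.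

Step 19. Once the aldehyde and the 8-hydroxyl are unmasked together under basic fluoride, E1cB loss of the 8-oxygen or retro-aldol cleavage of C8–C8a may outrun isolation. Fallback: C1 is kept at the alcohol level through the basic step. Adduct 23 with LiBH4 (1.1 equiv, THF, 0 °C) should give the bridged diol, F4 (hydroxymethyl on C8a and hydroxyl on C8, both endo), with release of menthone. Bu4NF (THF, −40 °C) should then open the bridge to the aldehyde-free enone, F5 (hydroxymethyl cis to the 8-hydroxyl). TEMPO/PhI(OAc)2 (CH2Cl2, 25 °C) should oxidise only the primary alcohol under non-basic conditions and comes back to the route at 26, which is taken directly into step 20.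

Step 20. The closure may go 5-exo instead of 6-endo, or silver may trigger rearrangement of the propargylic epoxide. Fallback: an electrophile-triggered closure followed by reduction. Compound 26 with I2 and NaHCO3 (MeCN, 0 °C) should cyclise 6-endo through the iodonium/pyrylium pathway to 4-iodopestaphilone D, F6. Hydrodeiodination with Pd(PPh3)4, HCO2H and Et3N (DMF, 25 °C) comes back to the route at 27.

**Further compounds**

F1 | step 17 | bridgehead iodide analogue of adduct 23 | C[C@@]12O[C@@](I)(C=C1O[Si](C(C)C)(C(C)C)C(C)C)[C@H]3C(=O)O[C@@]4(C[C@H](C)CC[C@H]4C(C)C)O[C@@H]23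
F2 | step 17 | lactol of F1 | C[C@@]12O[C@@](I)(C=C1O[Si](C(C)C)(C(C)C)C(C)C)[C@H]3C(O)O[C@@]4(C[C@H](C)CC[C@H]4C(C)C)O[C@@H]23
F3 | step 17 | (5R,6S)-5,6-dihydroxy-4-(hydroxymethylidene)-3-iodo-6-methylcyclohex-2-en-1-one | C[C@@]1(O)C(=O)C=C(I)C(=CO)[C@H]1O
F4 | step 19 | bridged diol from 23 (7-oxanorbornene silyl enol ether with endo hydroxymethyl on C8a and endo hydroxyl on C8) | C[C@@]12O[C@@](C#C[C@]5(C)O[C@H]5/C(C)=C/[C@@H](C)[C@H](C)O)(C=C1O[Si](C(C)C)(C(C)C)C(C)C)[C@@H](CO)[C@H]2O
F5 | step 19 | ring-opened enone with C1 as hydroxymethyl (5R,6S-diol, hydroxymethyl cis to the 5-hydroxyl) | C[C@@]1(O)C(=O)C=C(C#C[C@]2(C)O[C@H]2/C(C)=C/[C@@H](C)[C@H](C)O)[C@@H](CO)[C@H]1O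
F6 | step 20 | 4-iodopestaphilone D | C/C(=C\[C@@H](C)[C@H](C)O)[C@@H]1O[C@@]1(C)C1=C(I)C2=CC(=O)[C@@](C)(O)[C@H](O)C2=CO1
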